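All runs stem from a simulated flask with made-up constants, noise included.

Compare the mean rate of target formation over equal windows of the ash run, which is this flask followed so far, before guessing what stands in it.

| setting | ash | flask |
|---|---|---|
| substrate | 14 mM | 14 mM |
| partner | 1 equiv | 1.00 equiv |
| temperature | 80 °C | 80 °C |
| remark | the very flask that is asked about, followed so far |  |
| time |  | 6.0 h |

ash run (percent of the substrate charged)

| time / min | target / % |
|---|---|
| 40.0 | 13.5 |
| 80.0 | 16.0 |
| 120 | 16.4 |
| 150 | 17.1 |
| 180 | 17.7 |
| 240 | 17.9 |

(readings scatter by 0.3 percentage points)

- target, in percent of the substrate first charged, at 6.0 h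
- the remedy with the largest gain of target, or "none" below 2 percentage points (Thursday's / Saturday's / Sunday's / Friday's / none)
- target present, with what was taken out counted in, in percent of the substrate first charged, after Thursday's
- target present, with what was taken out counted in, in percent of the substrate first charged, after Saturday's

- target that was removed still counts
- the numbers in the tables scatter by 0.3 percentage points (one standard deviation)
- additions bring no volume worth counting
- the earlier runs do not show what temperature does; that part of a forecast is a guess

- Thursday's: change nothing and wait 2.0 h more
- Saturday's: at 6.0 h raise the temperature by 10 K, then wait 2.0 h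
- Sunday's: at 6.0 h add partner, 50.0% of the amount charged, then wait 2.0 h
- Friday's: at 6.0 h take out 90% of the target then present, then wait 2.0 h

In the ash run the target forms at 0.203 h⁻¹ of the charge up to 40.0 min, but at 0.00750 h⁻¹ between 120 min and 240 min, a fall that I read, within the scatter of the readings, as a factor of 27.0. If I assume first order in substrate and in partner, and let the target's own count measure their use, supply accounts for a factor of 1.48. That leaves 18.2 to something unseen, and these readings cannot say what.

The end can still be reckoned. The gain from 120 min to 240 min over the gain up to 120 min reads 0.0915; this reading, a ratio of two mean rates over equal windows in which time drops out, I call the window ratio q. If each window yields q of the one before, my flask stands at 18.0% at 6.0 h, and Thursday's, which is one more such window, adds 0.013 percentage points, well under 2 points. I guess Saturday's stays near that figure too. Partner is charged at 1.00 equiv, level with the substrate, so I suspect an unseen use of it and stake on Sunday's, as a bet.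

The forecast, which differs from my stake, gives 18.6%, 19% after Thursday's and 20% after Saturday's, and names Friday's, holding that “Equilibrium seems the likeliest reading”.

The flask gives 17.8%, then 17.8% after Thursday's and 17.8% after Saturday's; the largest gain is 17 points, from Sunday's.

    substrate + partner → intermediate A (k = 0.176 M⁻¹ s⁻¹, Ea = 55.0 kJ mol⁻¹)
    partner + intermediate A → intermediate B (k = 0.126 M⁻¹ s⁻¹, Ea = 47.0 kJ mol⁻¹)
    intermediate B → intermediate C (k = 0.0121 s⁻¹, Ea = 107 kJ mol⁻¹)
    intermediate B → side product (k = 0.00728 s⁻¹, Ea = 99.0 kJ mol⁻¹)
    intermediate C → target (k = 0.0470 s⁻¹, Ea = 93.0 kJ mol⁻¹)
    partner ⇌ dormant form (K = 1.34, k = 5.49 × 10⁻⁴ s⁻¹, Ea = 102 kJ mol⁻¹, ΔH = −38.0 kJ mol⁻¹)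
    (constants at 80 °C)

Thursday's real gain of 0.017 points stands beside the 0.013 points that q gave. The main reason for the stall in this flask is the wearing away of partner: the run without it reaches 62.4% at 6.0 h against 17.8%, and of partner, the limiting reagent, 0.0116% of the charge is still free at 360 min. For the neighbour flask read at 2.5 h, the end value from q, the reading at 120 min divided by one minus q, times the share of that end reached by then if each window of 120 min yields q of the one before, gives 17.1%; the computed result is 17.1%.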